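The data are calculated for substances that don't exist; noise was put on by code.

Amber holds less free monomer than ochre at the last reading, 81 % against 90 %, and amber carries more protic impurity, 0.26 M against 0.17 M.

| setting | ochre | amber | flask |
|---|---|---|---|
| free monomer | 0.24 M | 0.24 M | 0.24 M |
| protic impurity | 0.17 M | 0.26 M | 0.120 M |
| pre-initiator | 2 mol% | 2 mol% | 2 mol% |
| remark | run made earlier | run made earlier |  |
| time |  |  | 2.0 h |

| run | time / min | monomer in chains / % | free monomer / % |
|---|---|---|---|
| ochre | 10.0 | 0 | 96 |
| ochre | 20.0 | 0 | 98 |
| ochre | 50.0 | 0 | 93 |
| ochre | 120 | 1 | 90 |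
| amber | 10.0 | 1 | 97 |
| amber | 20.0 | 0 | 99 |
| amber | 50.0 | 1 | 97 |
| amber | 120 | 6 | 81 |

(each reading ± 2 percentage points)

- average number of monomer units in a chain (chains begun, living or dead) at 2.0 h
- part of the free monomer that has reacted at 2.0 h

- the average divides the monomer in chains by the number of chains begun, living and dead together
- the earlier runs do not show the number of chains; that part of a forecast is a guess

Turn the impurity first. Call monomer neither free nor in chains the missing share. If impurity removes free monomer at a rate proportional to [protic impurity][free monomer], with [protic impurity] nearly constant (pseudo-first-order), then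

missing share = 1 − exp(−k [protic impurity] t)

Ochre reads k = 0.00462 M⁻¹ min⁻¹ and amber 0.00446 M⁻¹ min⁻¹. Their mean, 0.00454 M⁻¹ min⁻¹, is the quench constant, the first-order loss per unit of impurity, a reading that carries the scatter.

At 0.120 M the time constant is 30.6 h, long against the 2.0 h run, so the missing share grows nearly in step with time and reaches 6.33 %. Turn the free monomer, and [free monomer] cancels from this share. Pre-initiator stood at 2 mol% in both runs, so they do not show its effect. Adding ochre's 1 % in chains, this reckoning commits to 7.33 % reacted.

The forecast differs: 6 % reacted (2 % to 12 %) and a chain average of 3 (1 to 15), on the ground that “The loss scales roughly as impurity to the power 1.5”.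

The flask gives 10.3 % reacted and a chain average of 8.34.

    free monomer + initiator → living end + monomer in chains (k = 0.0270 M⁻¹ min⁻¹)
    free monomer + living end → monomer in chains + living end, rate k2*[living end]*[free monomer] (k = 0.690 M⁻¹ min⁻¹)
    protic impurity + free monomer → quenched substrate (k = 0.00490 M⁻¹ min⁻¹)
    pre-initiator → initiator (k = 0.0100 min⁻¹)

The reckoned 6.33 % stands beside 6.31 % of quenched substrate in the flask, and the remaining reacted monomer is the 3.96 % in chains. The length of the run holds the chain average down in part: left ten times as long, the flask averages 42.7, against 8.34. The neighbour flask charged with 0.41 M of free monomer holds 0.120 M of impurity, so the quench constant gives 6.33 %, and that neighbour holds 5.94 % of quenched substrate.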